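**Strategy.** The route rests on cutting the O–CMe2 bond of pyran 1 (the CMe2 pyran on quinolone 1). Read that way, the ten aliphatic carbons – the ring-fusion carbons C-a (CH beside CMe2) and C-b (OCH), CMe2, C-c (CH carrying the side chain) and the side chain – are a lavandulyl unit, i.e. trans-chrysanthemic acid with the cyclopropane bond between its gem-dimethyl and alkenyl-bearing carbons broken. In one operation a Lewis acid opens the side-chain epoxide of a 3-[(1S)-chrysanthemoyl]-4-hydroxyquinolone, the cyclopropane unzips to an E-alkene and a tertiary cation, and the quinolone 4-oxygen closes pyran 1, with C-a carried unchanged from the chiral pool. Pyran 2 follows by reduction, O-arylation, Friedel–Crafts closure and hydration.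

Key step: step 3

Remark on the chemistry: acid 2 is assumed purchasable as the single (1S,3S) enantiomer (otherwise it is resolved from the commercial racemic trans acid with a chiral amine before step 1). Epoxide 6 is carried as both oxirane epimers because that centre is destroyed in step 3. The SMILES of acid, precursor, key product and target were checked against one another and are consistent: C1 of the acid becomes C-a, and the target is C-a R, C-b S, C-c R. Primed locants refer to quinolone 2, which carries pyran 2.

**Step 1**
Reactants: 1 4-hydroxy-1-methylquinolin-2(1H)-one; 2 (1S,3S)-(−)-trans-chrysanthemic acid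
Product: 5 3-[(1S,3S)-trans-chrysanthemoyl]-4-hydroxy-1-methylquinolin-2(1H)-one, via (1S,3S)-chrysanthemoyl chloride 3 (not isolated), via 1-methyl-2-oxo-1,2-dihydroquinolin-4-yl (1S,3S)-chrysanthemate 4 (not isolated)
Conditions: 2, (COCl)2, cat. DMF, CH2Cl2, 0 °C to rt, evaporate; then 1, Et3N, CH2Cl2, 0 °C to rt; then DMAP (1.0 equiv), 40 °C
Reagents that add atoms: none
Why: Acyl chloride formation, O-acylation of the vinylogous acid 1 and a DMAP-mediated O-to-C acyl shift (Fries-type rearrangement through an acylpyridinium–enolate ion pair) should give the hydrogen-bonded 3-acyl enol, and both cyclopropane stereocentres survive because a cyclopropyl α-carbon resists enolisation.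

**Step 2**
Reactants: 5 3-[(1S,3S)-trans-chrysanthemoyl]-4-hydroxy-1-methylquinolin-2(1H)-one
Product: 6 3-{[(1S,3S)-3-(3,3-dimethyloxiran-2-yl)-2,2-dimethylcyclopropyl]carbonyl}-4-hydroxy-1-methylquinolin-2(1H)-one (both oxirane epimers)
Conditions: dimethyldioxirane (1.05 equiv, acetone solution), CH2Cl2, −20 °C; evaporate cold, use directly
Reagents that add atoms: dimethyldioxirane, CC1(C)OO1
Why: Dioxirane epoxidation (concerted oxygen transfer) should select the electron-rich trisubstituted alkene over the electron-poor enol double bond under neutral, acid-free conditions that spare the sensitive cyclopropyl oxirane; the new oxirane centre forms as both epimers, which is immaterial because step 3 destroys it.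

**Step 3**
Reactants: 6 epoxide of the 3-chrysanthemoyl-4-hydroxyquinolone (both oxirane epimers)
Product: 7 (3S)-3-[(1E)-3-hydroxy-3-methylbut-1-en-1-yl]-2,2,6-trimethyl-2,3-dihydro-4H-pyrano[3,2-c]quinoline-4,5(6H)-dione
Conditions: BF3·OEt2 (2.2 equiv), CH2Cl2, −78 to −40 °C, short contact; pH 7 phosphate buffer quench at −78 °C
Reagents that add atoms: none
Why: Proposed new method: BF3 ionises the oxirane C–O bond at the carbon attached to the cyclopropane, the resulting cyclopropylcarbinyl cation opens by cleavage of the ring bond to the gem-dimethyl carbon (E-alkene plus tertiary cation), and the enolic 4-oxygen captures that cation with loss of its proton; the closest known reaction types are the cyclopropylcarbinyl-to-homoallyl opening of the Julia olefin synthesis and the acid-induced chrysanthemyl-to-lavandulyl rearrangement. Pyran 1 closes by attack of O4 on the CMe2 carbon, formally 6-exo-tet with the breaking cyclopropane bond outside the new ring. No stereocentre is created: C-a is the former C1 of the acid, none of its four bonds changes, and the E geometry follows from the bisected cation in which the CMe2O group points away from the cis ring methyl. Three selectivities are needed: oxirane cleavage at the carbinyl and not the tertiary carbon is secured by the cyclopropane Walsh orbitals, with charge passing on to the gem-dimethyl carbon; cleavage of that ring bond and not the other is secured because the alternative would place the cation next to the ketone; capture by O4 and not by the lactam oxygen is to be secured by using BF3 in excess, which keeps the more basic lactam oxygen as its adduct. Low temperature, short contact and a neutral quench are meant to prevent enolisation or retro-oxa-Michael opening at C-a.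

**Step 4**
Reactants: 7 (3S)-3-alkenyl-pyrano[3,2-c]quinoline-4,5-dione
Product: 8 (3R,4S)-4-hydroxy-3-[(1E)-3-hydroxy-3-methylbut-1-en-1-yl]-2,2,6-trimethyl-3,4-dihydro-2H-pyrano[3,2-c]quinolin-5(6H)-one (3-alkenyl and 4-OH cis)
Conditions: LiBH(s-Bu)3 (2.2 equiv), THF, −78 °C; H2O quench at −78 °C
Reagents that add atoms: none
Why: 1,2-Reduction by the bulky trialkylborohydride should deliver hydride to the face opposite the C-a alkenyl group, so that C-b is set cis to C-a by substrate control, while the low basicity of the reagent at −78 °C spares the enolisable C-a–H.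

**Step 5**
Reactants: 1 4-hydroxy-1-methylquinolin-2(1H)-one
Product: 9 4-chloro-1-methylquinolin-2(1H)-one
Conditions: POCl3 (neat), 90 °C; ice-water work-up
Reagents that add atoms: phosphoryl chloride, O=P(Cl)(Cl)Cl
Why: Deoxychlorination of the 4-hydroxy group of a 2-quinolone with POCl3 (through the dichlorophosphate) is a standard reaction, and the N-methyl lactam cannot be converted into a stable 2-chloro compound.

**Step 6**
Reactants: 8 cis-diol (3R,4S); 9 4-chloro-1-methylquinolin-2(1H)-one
Product: 10 (3R,4S)-3-[(1E)-3-hydroxy-3-methylbut-1-en-1-yl]-2,2,6-trimethyl-4-[(1-methyl-2-oxo-1,2-dihydroquinolin-4-yl)oxy]-3,4-dihydro-2H-pyrano[3,2-c]quinolin-5(6H)-one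
Conditions: NaH (1.05 equiv), DMF, 0 °C; then 9, 0 °C to rt
Reagents that add atoms: none
Why: Nucleophilic aromatic substitution (addition–elimination) of the secondary alkoxide at C4 of the vinylogous carbamoyl chloride 9 should give the aryl ether with C-b unchanged, since the C-b–O bond is not touched, the tertiary hydroxyl being the more hindered and less acidic of the two.

**Step 7**
Reactants: 10 aryl ether with free tertiary allylic alcohol
Product: 11 bis-pyranoquinolone with a 2-methylprop-1-enyl group at C-c (C-a R, C-b S, C-c R; pyran 1 and pyran 2 cis-fused at C-a/C-b, alkenyl group trans to CMe2)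
Conditions: BF3·OEt2 (0.2 equiv), 4 Å molecular sieves, CH2Cl2, −40 to −20 °C
Reagents that add atoms: none
Why: Acid-induced loss of water from the tertiary allylic alcohol gives a dimethylallyl cation that the C3 position of quinolone 2 (the nucleophilic carbon of its 4-alkoxy enol ether) attacks at the secondary terminus in an intramolecular Friedel–Crafts allylation (6-exo), closing pyran 2; C-c is set by the chair-like transition state that keeps the alkenyl group trans to the CMe2 branch on C-a, which is also the thermodynamically preferred arrangement.

**Step 8**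
Reactants: 11 bis-pyranoquinolone with the 2-methylprop-1-enyl group
Product: 12 target, bis-pyranoquinolone with a 2-hydroxy-2-methylpropyl group at C-c (C-a R, C-b S, C-c R)
Conditions: Co(acac)2 (20 mol %), PhSiH3, O2 (1 atm), THF, rt
Reagents that add atoms: dioxygen, O=O
Why: Mukaiyama hydration (hydrogen-atom transfer from a cobalt hydride to the trisubstituted alkene, then capture of the tertiary radical by O2) gives the Markovnikov tertiary alcohol without touching a stereocentre, the tetrasubstituted quinolone double bonds being inert to hydrogen-atom transfer.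

**Compound list**
1 | 4-hydroxy-1-methylquinolin-2(1H)-one | Cn1c(=O)cc(O)c2ccccc21 | starting material
2 | (1S,3S)-(−)-trans-chrysanthemic acid | CC(C)=C[C@H]1[C@H](C(=O)O)C1(C)C | starting material
3 | (1S,3S)-chrysanthemoyl chloride | CC(C)=C[C@H]1[C@H](C(=O)Cl)C1(C)C | intermediate
4 | 1-methyl-2-oxo-1,2-dihydroquinolin-4-yl (1S,3S)-chrysanthemate | CC(C)=C[C@H]1[C@H](C(=O)Oc2cc(=O)n(C)c3ccccc23)C1(C)C | intermediate
5 | 3-[(1S,3S)-trans-chrysanthemoyl]-4-hydroxy-1-methylquinolin-2(1H)-one | Cn1c(=O)c(C(=O)[C@@H]3C(C)(C)[C@H]3C=C(C)C)c(O)c2ccccc21 | intermediate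
6 | 3-{[(1S,3S)-3-(3,3-dimethyloxiran-2-yl)-2,2-dimethylcyclopropyl]carbonyl}-4-hydroxy-1-methylquinolin-2(1H)-one, both oxirane epimers | Cn1c(=O)c(C(=O)[C@@H]3C(C)(C)[C@H]3C4OC4(C)C)c(O)c2ccccc21 | intermediate
7 | (3S)-3-[(1E)-3-hydroxy-3-methylbut-1-en-1-yl]-2,2,6-trimethyl-2,3-dihydro-4H-pyrano[3,2-c]quinoline-4,5(6H)-dione | Cn1c(=O)c2c(c3ccccc31)OC(C)(C)[C@H](/C=C/C(C)(C)O)C2=O | intermediate
8 | (3R,4S)-4-hydroxy-3-[(1E)-3-hydroxy-3-methylbut-1-en-1-yl]-2,2,6-trimethyl-3,4-dihydro-2H-pyrano[3,2-c]quinolin-5(6H)-one | Cn1c(=O)c2c(c3ccccc31)OC(C)(C)[C@H](/C=C/C(C)(C)O)[C@@H]2O | intermediate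
9 | 4-chloro-1-methylquinolin-2(1H)-one | Cn1c(=O)cc(Cl)c2ccccc21 | intermediate
10 | (3R,4S)-3-[(1E)-3-hydroxy-3-methylbut-1-en-1-yl]-2,2,6-trimethyl-4-[(1-methyl-2-oxo-1,2-dihydroquinolin-4-yl)oxy]-3,4-dihydro-2H-pyrano[3,2-c]quinolin-5(6H)-one | Cn1c(=O)c2c(c3ccccc31)OC(C)(C)[C@H](/C=C/C(C)(C)O)[C@@H]2Oc2cc(=O)n(C)c3ccccc23 | intermediate
11 | bis-pyranoquinolone with 2-methylprop-1-enyl at C-c (C-a R, C-b S, C-c R) | Cn1c(=O)c2c(c3ccccc31)OC(C)(C)[C@H]1[C@@H]2Oc2c(c(=O)n(C)c3ccccc23)[C@@H]1C=C(C)C | intermediate
12 | CNP0202276.1, bis-pyranoquinolone with 2-hydroxy-2-methylpropyl at C-c (C-a R, C-b S, C-c R) | Cn1c(=O)c2c(c3ccccc31)OC(C)(C)[C@H]1[C@@H]2Oc2c(c(=O)n(C)c3ccccc23)[C@@H]1CC(C)(C)O | target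

**Step count.** Total: 8 steps. Longest linear sequence: 7 steps (steps 1–4 and 6–8 from acid 2); step 5 is a one-step side branch from 1.

**Steps most likely to fail**

1. Step 3 (proposed new method). The failure modes are these:
   - The hydrogen-bonded resting rotamer of 6 holds the acyl side chain on the lactam side, so the tertiary cation may be captured by the lactam oxygen despite the BF3 adduct.
   - The cation may lose a proton to an isopropenyl diene.
   - The oxirane may open at its tertiary carbon and undergo a hydride shift.
   - C-a may lose configuration by enolisation.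

   Fallback, known pericyclic chemistry, setting out from 1 and returning at 11 (steps 1–7 are replaced, step 8 finishes): condensation of 1 with 3-methylbut-2-enal (pyridine, 110 °C; Knoevenagel condensation then oxa-6π electrocyclisation) gives 2,2,6-trimethyl-2,6-dihydro-5H-pyrano[3,2-c]quinolin-5-one (N-methylflindersine) F1. On heating in xylene in a sealed tube, part of F1 opens to the 1-oxatriene 1-methyl-3-(3-methylbut-2-en-1-ylidene)quinoline-2,4(1H,3H)-dione F2. F2 should add as an oxa-diene across the pyran C3=C4 bond of unchanged F1 in a hetero-Diels–Alder reaction: oxygen bonds to C-b and C-c to C-a, and suprafacial addition makes the C-a/C-b fusion cis. The diastereomer with the alkenyl group trans to CMe2 is isolated as the racemate and separated on a chiral stationary phase into 11 and the enantiomer of 11 F3.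

2. Step 6. The alkoxide of 8 may fragment by an oxyanion-driven retro-cycloaddition, the tertiary alkoxide may be arylated in competition, or substitution at the hindered secondary centre may be too slow. Fallback, setting out from 8 and 9 and returning at 10: palladium-catalysed C–O cross-coupling (Pd2(dba)3, RockPhos, Cs2CO3, toluene, 80 °C). Compound 9 adds oxidatively to zerovalent palladium, only the secondary alcohol binds, and reductive elimination forms the ether, while the weak carbonate base keeps the free alkoxide concentration low. This fallback makes no new compound (entry F0).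

3. Step 7. Ionisation may occur at the doubly activated C-b–O ether bond instead of the allylic alcohol, which would scramble the connectivity; the allyl cation may lose a proton to a diene; or facial selectivity at C-c may be poor. Fallback, setting out from 10 and returning at 12 (step 8 is then not needed): the C3′–C-c bond is made by a radical instead of a cation. NBS in MeCN at 0 °C should brominate the enol-ether carbon C3′ of quinolone 2 to give the 3′-bromo aryl ether F4. Bu3SnH and AIBN in benzene at 80 °C then generate the C3′ radical, which cyclises 6-exo-trig onto the E-alkene at C-c. The resulting secondary radical takes hydrogen from the stannane, so the saturated hydroxyalkyl chain forms directly. A chair-like transition state should again place the chain trans to CMe2.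

**Further compounds**
F1 | step 3 | 2,2,6-trimethyl-2,6-dihydro-5H-pyrano[3,2-c]quinolin-5-one (N-methylflindersine) | Cn1c(=O)c2c(c3ccccc31)OC(C)(C)C=C2
F2 | step 3 | 1-methyl-3-(3-methylbut-2-en-1-ylidene)quinoline-2,4(1H,3H)-dione | CN1C(=O)C(=CC=C(C)C)C(=O)c2ccccc21
F3 | step 3 | enantiomer of 11 | Cn1c(=O)c2c(c3ccccc31)OC(C)(C)[C@@H]1[C@H]2Oc2c(c(=O)n(C)c3ccccc23)[C@H]1C=C(C)C
F0 | step 6 | none | none
F4 | step 7 | (3R,4S)-4-[(3-bromo-1-methyl-2-oxo-1,2-dihydroquinolin-4-yl)oxy]-3-[(1E)-3-hydroxy-3-methylbut-1-en-1-yl]-2,2,6-trimethyl-3,4-dihydro-2H-pyrano[3,2-c]quinolin-5(6H)-one | Cn1c(=O)c2c(c3ccccc31)OC(C)(C)[C@H](/C=C/C(C)(C)O)[C@@H]2Oc2c(Br)c(=O)n(C)c3ccccc23
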